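(All constants are assumed; the run is a simulation.)

The ratio of coupling partner to substrate in the flask, 1.50 by charge, is the first thing to read.

substrate 0.0050 M; coupling partner 7.50 mM (fed, over 0.60 s); time 30 min; the fed solution adds 0.25 times the starting volume

    substrate + coupling partner → target + released group (k1 = 160 L mol⁻¹ s⁻¹)
    target ⇌ isomer of the product (K2 = 3.0, k2 = 0.040 s⁻¹)

- every charge counts on the volume at the start, and the solution that is fed holds the whole dose
- the reaction counts as stopped when no species that holds the substrate changes by six tenths of a point or more over the second half of the time
- run time (flask): 30 min

- the state of affairs at 30 min: stopped, and by what, or still going (the coupling partner has run out first / all of the substrate has reacted / forward and back rates have come level / it is still moving)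
- amount of target at 30 min, in percent of the substrate charged
- amount of isomer of the product at 30 min, in percent of the substrate charged

The reach of the flask is 100 %: the smaller of one and that ratio, the share of the substrate charged that the charge of coupling partner can take through the first step. The second step then shares what passes between target and isomer as one to 3.0, the equilibrium constant.

Now the settings by hand, one at a time. Halving the coupling partner brings the reach down to 75.0 % and isomer to 56.2 %. Adding partner leaves the reach where it stands, since the substrate, charged at less than the partner, is the limiting reagent.

Time is the next setting. The partner's curve is replaced by one constant level, the excess of its charge over the substrate's, taken in the volume after the feed, 2.00 mM. This makes the first step pseudo-first-order with an estimated substrate half-life of 2.17 s. The second step relaxes with a half-life of 13.0 s, and both are far shorter than 30 min. The feed lasts 0.60 s, less than that first half-life, and its volume thins concentrations, not shares of the charge.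

So this reckoning commits to substrate at 0 %, target at 25.0 %, isomer at 75.0 %, and an end by spent substrate.

The forecast names this end: forward and back rates have come level. It puts target at 25 % and isomer at 75 %, reasoning “so it is fully equilibrated”. It shares these percentages with the reckoning above and differs on the state.

The flask ends thus: all of the substrate has reacted. At 30.0 min substrate stands at 0 % and coupling partner at 33.3 % of its own charge, with target 25.0 % and isomer 75.0 %, as a reach of 100 % splits. The neighbour flask holds 0.013 M of substrate with the other charges and the time unchanged, so its reach falls to 57.7 %, and the same split gives target 14.4 % and isomer 43.3 %. At 30.0 min the neighbour flask reads target 14.4 %, isomer 43.3 %, coupling partner 0 % of its own charge, and substrate 42.3 %.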